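## Analysis of the target

Quercetin 3,3'-bissulfate (17) is a flavonol: ring A is fused to the 4-pyranone ring C, and the catechol-derived ring B sits on C2. The molecule is flat and achiral, so no stereocentre has to be delivered, and the one that appears on the way (C2 of a flavanone) is erased by dehydrogenation. The difficulty lies in telling five oxygen substituents apart: O3 and O3' must carry SO3H, while O4', O5 and O7 must end as free phenols. The two sulfate monoesters are the sensitive groups, above all the enol-type sulfate on O3 next to the C4 carbonyl, which is lost in acid, so both must come in late and then see only neutral conditions. The neighbouring catechol oxygens O3' and O4' are the hardest pair to distinguish on a finished flavonoid, so their difference is best bought with a starting material. The plan rests on ring A: C5, C7 and C8a carry oxygen in a 1,3,5 pattern, and C4a, flanked by two of them, carries the acyl carbon C4. This is the pattern of three acetate units folded by a Claisen condensation onto a cinnamoyl unit, which supplies C4, C3, C2 and ring B. The C3 oxygen belongs to neither unit and has to be added by oxidation.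

## Retrosynthetic reasoning

**17 to 16.** The three O–benzyl bonds at O4', O5 and O7 are cut last. Sulfate monoesters tolerate neither acid nor heat, so the final deprotection must be neutral, and hydrogenolysis is the one that qualifies. The forward step has to cleave three benzyl ethers without touching the S–O bonds or the C2=C3 bond.

**16 to 15.** Both O–S bonds are cut together. In 15 the only free hydroxyls are those at C3 and C3', so the sulfation needs no selectivity. The regiochemistry is decided by the protecting-group pattern, not by the reagent.

**15 to 14.** The methoxymethyl acetal on O3' is removed. This acetal, paired with the benzyl ether on O4', is what distinguishes the two catechol oxygens, and the pair is carried unchanged from aldehyde 1. Acid can be used here because benzyl ethers and the flavonol core are acid-stable and no sulfate is yet present.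

**14 to 12 (through 13).** The C3–O bond is cut. Oxygen is put onto C3 by epoxidation of the C2=C3 bond of flavone 12 and acid opening of epoxide 13. The oxidant is electrophilic, so every phenol must be capped, which is why O5 also carries a benzyl group in 12.

**12 to 11 to 10 to 9.** The benzyl groups on O5 and O7 and the C2–C3 unsaturation are removed in the order that reactivity dictates.
- The free, acidic 7-OH of flavanone 9 can be benzylated under mild base, giving 10.
- The chelated 5-OH needs forcing base, which a flavanone would answer by ring opening. Dehydrogenation to 11 is therefore placed in between; it also deletes the C2 stereocentre.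
- Flavone 11 is stable to base and is benzylated at O5 to give 12.

**9 to 8 to 7 to 6 (key disconnection).** Two bonds are cut:
- O1–C2, by a retro-oxa-Michael reaction, gives chalcone 8.
- The ring A bond from C4a to the neighbouring oxygen-bearing carbon (C5 or C8a, equivalent in 8), by a retro-Claisen reaction, gives the open-chain triketo ester 7.

Ester 7 is the methanolysis product of pyrone 6, which serves as its stable, storable form. The side-chain carbon of 6 is bonded to pyrone C6 and cannot reach the lactone carbon across the planar ring, so 6 itself cannot cyclize; it must first be opened to 7. Cutting here turns an aromatic ring into a chain of alternating carbonyls, which can be assembled by enolate chemistry with no aromatic substitution and no regiochemical question on ring A. The forward reaction has to open the lactone, fold the chain by Claisen and not aldol condensation, and then close ring C.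

**6 to 5 and 4.** The bond between the side-chain methylene and the ketone carbon is cut. The methylene is the methyl group of lactone 5, made nucleophilic by double deprotonation. The acyl carbon comes from the N-methoxy-N-methylamide 4, chosen because its tetrahedral adduct does not collapse before work-up.

**4 to 2 and 3; 2 to 1.** The C=C bond is cut to aldehyde 2 and phosphonate 3 (Horner–Wadsworth–Emmons). Aldehyde 2 is the acetal of the commercial phenol 1.

## Alternatives that were turned down

**Alternative 1:** Ring C is cut at C4a–C4, C4–C3 and O1–C2. The flavone 4',5,7-tri-O-benzyl-3'-O-(methoxymethyl)luteolin (A1) then falls into three components: 3,5-bis(benzyloxy)-2-iodophenol (A2), carbon monoxide (A4) as C4, and 1-(benzyloxy)-4-ethynyl-2-(methoxymethoxy)benzene (A3) as C3, C2 and ring B.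
- Forward reaction: zerovalent palladium inserts into the C–I bond of A2, A4 inserts, the acylpalladium couples with A3 in an amine base to an ynone, and the phenol closes onto it 6-endo-dig to give A1.
- For: it is convergent and arrives at the flavone oxidation level with all three benzyl ethers in place. A1 is the same compound as 12, so steps 5 to 7 of the chosen route would be saved. On step economy after the ring closure this alternative is stronger.
- Against: the iodine of A2 sits between a hydroxyl and a benzyloxy group on an electron-rich ring, which slows oxidative addition. Making A2 needs a desymmetrized ring A ether and an iodination that must choose between the doubly activated positions ortho and para to the hydroxyl. The ynone can close 5-exo-dig to an aurone, and coupling without insertion of A4 leads to a 2-arylbenzofuran. A toxic gas under pressure is required.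
- Comparison: the chosen strategy builds ring A instead of buying and halogenating it, so no aromatic regiochemistry arises and no transition metal is needed in the ring-forming step. It pays for this with a lower oxidation level than that of A1, which must be corrected in step 6.

**Alternative 2:** Ring A is cut at C5–C6, C7–C8 and C4a–C5. Rings C and B with the C3 oxygen are kept in a pyranone diazoketone, 6-[4-(benzyloxy)-3-(methoxymethoxy)phenyl]-2-(diazoacetyl)-5-(methoxymethoxy)-4H-pyran-4-one (A6), to be derived from kojic acid (A8). C6 and C7 come from (triisopropylsilyloxy)acetylene (A7). The product of the ring closure is 4'-O-benzyl-3,3'-bis-O-(methoxymethyl)-7-O-(triisopropylsilyl)quercetin (A5).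
- Forward reaction: irradiation of A6 triggers a Wolff rearrangement to a pyranonylketene. This undergoes [2+2] addition with A7, the cyclobutenone opens on heating, and 6π electrocyclization with tautomerization gives A5.
- For: the C3 oxygen is present from the start, so no C3 oxidation is needed, and O5 (free) and O7 (silylated) emerge differentiated in A5. On oxidation-state economy this alternative is stronger.
- Against: A6 is far from A8. It requires arylation of A8 at the position next to the ring oxygen, oxidation of the hydroxymethyl group to the acid, and diazoketone formation with a hazardous diazoalkane. The 4-pyranone chromophore absorbs in the same region as the diazoketone, A7 is hydrolytically fragile, and the silyl ether of A5 must survive the later acid removal of two acetals.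
- Comparison: the risk is spread over a long synthesis of A6 and over the photochemical ring closure, whereas the chosen route reaches its precursor 6 in three steps and concentrates the risk in one operation.

**Alternative 3:** Only the C3–C4 bond of ring C is cut. The protected dihydroflavonol 4',5,7-tri-O-benzyl-3'-O-(methoxymethyl)dihydroquercetin (A9) then opens to the dialdehyde 2,4-bis(benzyloxy)-6-[1-[4-(benzyloxy)-3-(methoxymethoxy)phenyl]-2-oxoethoxy]benzaldehyde (A10).
- Forward reaction: a triazolium-derived carbene adds to the ring A aldehyde of A10, and the resulting acyl anion equivalent attacks the aliphatic aldehyde (6-exo-trig). This forms C3–C4 and gives A9 as a racemic mixture of diastereomers, which a single dehydrogenation would convert into 14.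
- For: the C3 oxygen arrives with the ring closure, the conditions are metal-free and all benzyl ethers are already in place in A9. One oxidation is needed afterwards, against two in the chosen route, so this alternative is stronger on the late stage.
- Against: the chemoselectivity runs against inherent reactivity. The carbene adds faster to the unhindered aliphatic aldehyde than to the electron-rich, doubly ortho-substituted aromatic one. The acyl anion equivalent of an α-aryloxy aldehyde expels the aryloxide (internal redox), which cleaves A10 instead of closing it to A9. A10 is also an easily enolized α-aryl-α-aryloxy aldehyde, and its preparation needs an O-alkylation of a hindered phenol and redox adjustments with the other aldehyde masked.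
- Comparison: the closure to A9 has to override the inherent preference of the carbene, whereas the ring-forming step of the chosen route belongs to a substrate class with direct analogy and uses a precursor made in three steps.

Key step: step 4

Remark on the chemistry: sulfate monoesters are robust only as salts, so 16 is carried as its pyridinium salt (the pyridinium ion stays protonated beside the strongly acidic sulfate and should not poison Pd/C) and 17 is set free from its salt by cold H+ exchange; both are written in the protonated form of the target SMILES, and compounds 9, 10 and 13 are racemic.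

## Route

Step 1
Reactants: 1 4-(benzyloxy)-3-hydroxybenzaldehyde
Product: 2 4-(benzyloxy)-3-(methoxymethoxy)benzaldehyde
Conditions: MOMCl, i-Pr2NEt, CH2Cl2, 0 °C to rt
Reagents that add atoms: chloromethyl methyl ether, COCCl
Why: O-Alkylation of the phenol with an α-chloro ether (Williamson-type acetal formation); it fixes the benzyl/methoxymethyl difference between O4' and O3', and the acetal withstands all basic and oxidative steps up to step 9.

Step 2
Reactants: 2 4-(benzyloxy)-3-(methoxymethoxy)benzaldehyde, 3 diethyl [2-[methoxy(methyl)amino]-2-oxoethyl]phosphonate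
Product: 4 (E)-3-[4-(benzyloxy)-3-(methoxymethoxy)phenyl]-N-methoxy-N-methylprop-2-enamide
Conditions: NaH, THF, 0 °C to rt
Reagents that add atoms: none
Why: Horner–Wadsworth–Emmons olefination; the stabilized phosphonate anion should give the (E)-alkene under thermodynamic control and delivers the acyl donor for step 3 directly.

Step 3
Reactants: 5 triacetic acid lactone (4-hydroxy-6-methyl-2H-pyran-2-one), 4 (E)-3-[4-(benzyloxy)-3-(methoxymethoxy)phenyl]-N-methoxy-N-methylprop-2-enamide
Product: 6 6-[(E)-4-[4-(benzyloxy)-3-(methoxymethoxy)phenyl]-2-oxobut-3-enyl]-4-hydroxy-2H-pyran-2-one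
Conditions: 5, LiN(i-Pr)2 (2.2 equiv), THF–DMPU, −78 to 0 °C; then 4, −78 to −20 °C; AcOH, H2O
Reagents that add atoms: none
Why: Acylation of the dianion of 5, which reacts at the methyl carbon, its last-formed and most nucleophilic site (vinylogous enolate). The N-methoxy-N-methylamide gives a chelated tetrahedral adduct that collapses only on work-up, so the product ketone is not exposed to base or to a second addition. A hard lithium carbanion and a β-aryl enamide favour attack at the carbonyl over conjugate addition.

Step 4
Reactants: 6 6-[(E)-4-[4-(benzyloxy)-3-(methoxymethoxy)phenyl]-2-oxobut-3-enyl]-4-hydroxy-2H-pyran-2-one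
Product: 9 racemic 4'-O-benzyl-3'-O-(methoxymethyl)eriodictyol, via triketo ester magnesium chelate 7 (not isolated), via trihydroxychalcone 8 (not isolated)
Conditions: Mg(OMe)2 (excess), MeOH, reflux; AcOH to pH 5; then NaOAc, EtOH, reflux
Reagents that add atoms: none
Why: Mg(OMe)2 deprotonates 6 and methoxide adds to the lactone carbonyl, opening the pyrone to the methyl 3,5,7-trioxo ester 7, which is held as a magnesium chelate of its 5,7-dicarbonyl enolate. Ring opening has to come first, because the side-chain carbon of 6 is bonded to pyrone C6 and cannot reach the lactone carbon across the planar ring. In 7 the chelated carbanion at C6 attacks the ester carbon C1 (Dieckmann-type Claisen condensation, 6-exo-trig), methoxide leaves and enolization gives chalcone 8 with ring A aromatic; the closest known reaction type is the Mg(OMe)2-mediated Claisen cyclization of 6-(2-oxoalkyl)-4-hydroxy-2-pyrones and of 3,5,7-triketo esters to acylphloroglucinols. After neutralization, NaOAc lets one of the two equivalent ortho hydroxyls of 8 add to the enone β-carbon (oxa-Michael addition, 6-endo-trig), which closes ring C. The new stereocentre C2 is formed without any controlling element, so 9 is racemic, which is of no consequence because C2 becomes sp2 in step 6. The selectivity needed is Claisen folding (C6 onto C1) over aldol folding (C2 onto C7) and over conjugate additions to the cinnamoyl enone. It is secured by the magnesium chelate, which places the nucleophile at C6 and ties up the C5 and C7 carbonyls as a poorly electrophilic enolate so that the ester is the only free acceptor, and by the irreversible aromatization, which drains the reversible side equilibria.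

Step 5
Reactants: 9 racemic 4'-O-benzyl-3'-O-(methoxymethyl)eriodictyol
Product: 10 racemic 4',7-di-O-benzyl-3'-O-(methoxymethyl)eriodictyol
Conditions: BnBr (1.05 equiv), K2CO3, acetone, rt
Reagents that add atoms: benzyl bromide, BrCc1ccccc1
Why: Williamson ether synthesis; the 7-OH, para to the carbonyl, is the most acidic hydroxyl, while the 5-OH is locked in a hydrogen bond to C4=O and stays untouched under one equivalent of halide and mild base.

Step 6
Reactants: 10 racemic 4',7-di-O-benzyl-3'-O-(methoxymethyl)eriodictyol
Product: 11 4',7-di-O-benzyl-3'-O-(methoxymethyl)luteolin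
Conditions: DDQ, 1,4-dioxane, reflux
Reagents that add atoms: none
Why: Quinone dehydrogenation of a flavanone to a flavone; hydride is taken from C2 (benzylic, next to O1 and to an alkoxy-substituted aryl) and a proton from C3. The chelated 5-OH and unactivated benzyl ethers are tolerated, and the C2 stereocentre disappears.

Step 7
Reactants: 11 4',7-di-O-benzyl-3'-O-(methoxymethyl)luteolin
Product: 12 4',5,7-tri-O-benzyl-3'-O-(methoxymethyl)luteolin
Conditions: BnBr, K2CO3, DMF, 70 °C
Reagents that add atoms: benzyl bromide, BrCc1ccccc1
Why: Williamson ether synthesis under forcing conditions; the chelated 5-OH reacts only in a polar solvent with heating, which is safe now that ring C is aromatic and can no longer open by β-elimination.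

Step 8
Reactants: 12 4',5,7-tri-O-benzyl-3'-O-(methoxymethyl)luteolin
Product: 14 4',5,7-tri-O-benzyl-3'-O-(methoxymethyl)quercetin, via flavone 2,3-epoxide 13 (not isolated)
Conditions: DMDO (acetone solution), CH2Cl2, 0 °C to rt; then p-TsOH·H2O (cat.), CH2Cl2, rt
Reagents that add atoms: dimethyldioxirane, CC1(C)OO1
Why: Dioxirane epoxidation of the C2=C3 bond under neutral conditions (all phenols are capped, so no phenol oxidation competes). Acid then opens oxirane 13 at C2 to a cation stabilized by O1 and the aryl group, and loss of H3 gives the 3-hydroxyflavone; the two transient stereocentres of 13 do not matter. This is the known flavone-to-flavonol sequence, and a partial loss of the methoxymethyl acetal under the acid would only anticipate step 9.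

Step 9
Reactants: 14 4',5,7-tri-O-benzyl-3'-O-(methoxymethyl)quercetin
Product: 15 4',5,7-tri-O-benzylquercetin
Conditions: HCl (aq.), MeOH–THF, 50 °C
Reagents that add atoms: none
Why: Acid-catalysed methanolysis of the aryl methoxymethyl acetal; benzyl ethers and the flavonol core are stable to these conditions, so exactly the 3- and 3'-hydroxyls are left free.

Step 10
Reactants: 15 4',5,7-tri-O-benzylquercetin
Product: 16 4',5,7-tri-O-benzylquercetin 3,3'-bis(hydrogen sulfate)
Conditions: SO3·pyridine (excess), pyridine, rt to 40 °C
Reagents that add atoms: sulfur trioxide–pyridine complex, [O-]S(=O)(=O)[n+]1ccccc1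
Why: O-Sulfation by SO3 transfer from an amine complex; the enolic 3-OH and the phenolic 3'-OH are the only free hydroxyls, so exhaustive sulfation is regiochemically defined, and the basic medium keeps both esters as pyridinium salts.

Step 11
Reactants: 16 4',5,7-tri-O-benzylquercetin 3,3'-bis(hydrogen sulfate)
Product: 17 quercetin 3,3'-bissulfate
Conditions: H2 (1 atm), Pd/C, MeOH–THF, rt; then H+ exchange resin, 0 °C, freeze-drying
Reagents that add atoms: none
Why: Catalytic hydrogenolysis of the three benzyl ethers under neutral conditions; sulfate monoester salts and the tetrasubstituted C2=C3 bond of the flavonol are not reduced at ambient pressure.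

## Compound list

1 | 4-(benzyloxy)-3-hydroxybenzaldehyde | O=Cc1ccc(OCc2ccccc2)c(O)c1 | starting material
2 | 4-(benzyloxy)-3-(methoxymethoxy)benzaldehyde | O=Cc1ccc(OCc2ccccc2)c(OCOC)c1 | intermediate
3 | diethyl [2-[methoxy(methyl)amino]-2-oxoethyl]phosphonate | CCOP(=O)(OCC)CC(=O)N(C)OC | starting material
4 | (E)-3-[4-(benzyloxy)-3-(methoxymethoxy)phenyl]-N-methoxy-N-methylprop-2-enamide | CON(C)C(=O)/C=C/c1ccc(OCc2ccccc2)c(OCOC)c1 | intermediate
5 | triacetic acid lactone (4-hydroxy-6-methyl-2H-pyran-2-one) | Cc1cc(O)cc(=O)o1 | starting material
6 | 6-[(E)-4-[4-(benzyloxy)-3-(methoxymethoxy)phenyl]-2-oxobut-3-enyl]-4-hydroxy-2H-pyran-2-one | O=C(/C=C/c1ccc(OCc2ccccc2)c(OCOC)c1)Cc1cc(O)cc(=O)o1 | intermediate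
7 | methyl (E)-9-[4-(benzyloxy)-3-(methoxymethoxy)phenyl]-3,5,7-trioxonon-8-enoate (present as its magnesium chelate, not isolated) | COC(=O)CC(=O)CC(=O)CC(=O)/C=C/c1ccc(OCc2ccccc2)c(OCOC)c1 | intermediate
8 | (E)-3-[4-(benzyloxy)-3-(methoxymethoxy)phenyl]-1-(2,4,6-trihydroxyphenyl)prop-2-en-1-one (not isolated) | O=C(/C=C/c1ccc(OCc2ccccc2)c(OCOC)c1)c1c(O)cc(O)cc1O | intermediate
9 | racemic 4'-O-benzyl-3'-O-(methoxymethyl)eriodictyol (2-[4-(benzyloxy)-3-(methoxymethoxy)phenyl]-5,7-dihydroxy-2,3-dihydro-4H-chromen-4-one) | O=C1CC(c2ccc(OCc3ccccc3)c(OCOC)c2)Oc2cc(O)cc(O)c21 | intermediate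
10 | racemic 4',7-di-O-benzyl-3'-O-(methoxymethyl)eriodictyol (7-(benzyloxy)-2-[4-(benzyloxy)-3-(methoxymethoxy)phenyl]-5-hydroxy-2,3-dihydro-4H-chromen-4-one) | O=C1CC(c2ccc(OCc3ccccc3)c(OCOC)c2)Oc2cc(OCc3ccccc3)cc(O)c21 | intermediate
11 | 4',7-di-O-benzyl-3'-O-(methoxymethyl)luteolin (7-(benzyloxy)-2-[4-(benzyloxy)-3-(methoxymethoxy)phenyl]-5-hydroxy-4H-chromen-4-one) | O=c1cc(-c2ccc(OCc3ccccc3)c(OCOC)c2)oc2cc(OCc3ccccc3)cc(O)c12 | intermediate
12 | 4',5,7-tri-O-benzyl-3'-O-(methoxymethyl)luteolin | O=c1cc(-c2ccc(OCc3ccccc3)c(OCOC)c2)oc2cc(OCc3ccccc3)cc(OCc3ccccc3)c12 | intermediate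
13 | racemic 2,3-epoxide of 12, oxirane cis-fused to ring C (4,6-bis(benzyloxy)-1a-[4-(benzyloxy)-3-(methoxymethoxy)phenyl]-1a,7a-dihydro-7H-oxireno[2,3-b]chromen-7-one, not isolated) | O=C1C2OC2(c2ccc(OCc3ccccc3)c(OCOC)c2)Oc2cc(OCc3ccccc3)cc(OCc3ccccc3)c21 | intermediate
14 | 4',5,7-tri-O-benzyl-3'-O-(methoxymethyl)quercetin | O=c1c(O)c(-c2ccc(OCc3ccccc3)c(OCOC)c2)oc2cc(OCc3ccccc3)cc(OCc3ccccc3)c12 | intermediate
15 | 4',5,7-tri-O-benzylquercetin | O=c1c(O)c(-c2ccc(OCc3ccccc3)c(O)c2)oc2cc(OCc3ccccc3)cc(OCc3ccccc3)c12 | intermediate
16 | 4',5,7-tri-O-benzylquercetin 3,3'-bis(hydrogen sulfate) | O=c1c(OS(=O)(=O)O)c(-c2ccc(OCc3ccccc3)c(OS(=O)(=O)O)c2)oc2cc(OCc3ccccc3)cc(OCc3ccccc3)c12 | intermediate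
17 | quercetin 3,3'-bissulfate | O=c1c(OS(=O)(=O)O)c(-c2ccc(O)c(OS(=O)(=O)O)c2)oc2cc(O)cc(O)c12 | target

## Step count and risk

Total step count: 11. Longest linear sequence: 11 steps, from 1 to 17; 3 and 5 are bought and enter directly.

**Step 4 (key step).** The open-chain triketo ester may fold the wrong way, by aldol attack of C2 on the C7 carbonyl. It may also be consumed by conjugate addition of methoxide, of the C4 carbon or of an enol oxygen to the cinnamoyl enone. The anionic pyrone may resist methanolysis. The fallback gives up the construction of ring A and buys it. It sets out from 2, which is condensed with 1-[2,4-bis(benzyloxy)-6-hydroxyphenyl]ethanone F1 (KOH, EtOH, rt; Claisen–Schmidt condensation) to the chalcone (E)-1-[2,4-bis(benzyloxy)-6-hydroxyphenyl]-3-[4-(benzyloxy)-3-(methoxymethoxy)phenyl]prop-2-en-1-one F2. This is closed with NaOAc in refluxing EtOH to racemic 5,7-bis(benzyloxy)-2-[4-(benzyloxy)-3-(methoxymethoxy)phenyl]-2,3-dihydro-4H-chromen-4-one F3, and dehydrogenation with DDQ in dioxane brings the route back at 12.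

**Step 3.** The dianion may add in conjugate fashion to the enamide instead of at the carbonyl, and the dilithium salt of 5 may stay poorly soluble, so that conversion stalls. The fallback sets out from 2. A Wittig reaction with Ph3P=CHCHO (toluene, 80 °C) gives (E)-3-[4-(benzyloxy)-3-(methoxymethoxy)phenyl]prop-2-enal F4. The dianion of 5 adds to this aldehyde at the carbonyl to give racemic 6-[(E)-4-[4-(benzyloxy)-3-(methoxymethoxy)phenyl]-2-hydroxybut-3-enyl]-4-hydroxy-2H-pyran-2-one F5. Oxidation of the allylic alcohol with MnO2 in CH2Cl2 returns to the route at 6.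

**Step 6.** The quinone may over-oxidize the electron-rich ring A phenol or the benzylic positions, while hydride abstraction from C2 is slow. The fallback sets out from 10 and uses halogenation and elimination instead of hydride abstraction. Iodine in pyridine at 90 °C iodinates the enol to racemic 7-(benzyloxy)-2-[4-(benzyloxy)-3-(methoxymethoxy)phenyl]-5-hydroxy-3-iodo-2,3-dihydro-4H-chromen-4-one F6. This loses hydrogen iodide to the solvent in the same flask and returns to the route at 11.

**Step 8.** The dioxirane may attack the benzylic C–H bonds of the three benzyl ethers and the electron-rich rings while the push–pull C2=C3 bond reacts slowly, and the epoxide may open with ring contraction. The fallback sets out from 12. LiN(i-Pr)2 in THF at −78 °C removes H3, and B(OMe)3 traps the anion as dimethyl [5,7-bis(benzyloxy)-2-[4-(benzyloxy)-3-(methoxymethoxy)phenyl]-4-oxo-4H-chromen-3-yl]boronate F7. Oxidation of the C–B bond with H2O2 and AcOH returns to the route at 14.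

**Step 10.** Sulfation of the chelated 3-OH may stay incomplete, and the 3-O-sulfate may hydrolyse during isolation, since the salt cannot be purified on silica. The fallback sets out from 15 and installs the sulfates as protected diesters. 2,2,2-Trichloroethyl chlorosulfate with Et3N and DMAP in THF gives 4',5,7-tri-O-benzylquercetin 3,3'-bis(2,2,2-trichloroethyl sulfate) F8, a neutral compound that can be chromatographed. Reductive removal of the trichloroethyl groups with Zn and HCO2NH4 in MeOH returns to the route at 16, obtained as its ammonium salt.

## Further compounds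

F1 | step 4 | 1-[2,4-bis(benzyloxy)-6-hydroxyphenyl]ethanone | CC(=O)c1c(O)cc(OCc2ccccc2)cc1OCc1ccccc1
F2 | step 4 | (E)-1-[2,4-bis(benzyloxy)-6-hydroxyphenyl]-3-[4-(benzyloxy)-3-(methoxymethoxy)phenyl]prop-2-en-1-one | O=C(/C=C/c1ccc(OCc2ccccc2)c(OCOC)c1)c1c(O)cc(OCc2ccccc2)cc1OCc1ccccc1
F3 | step 4 | racemic 5,7-bis(benzyloxy)-2-[4-(benzyloxy)-3-(methoxymethoxy)phenyl]-2,3-dihydro-4H-chromen-4-one | O=C1CC(c2ccc(OCc3ccccc3)c(OCOC)c2)Oc2cc(OCc3ccccc3)cc(OCc3ccccc3)c21
F4 | step 3 | (E)-3-[4-(benzyloxy)-3-(methoxymethoxy)phenyl]prop-2-enal | O=C/C=C/c1ccc(OCc2ccccc2)c(OCOC)c1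
F5 | step 3 | racemic 6-[(E)-4-[4-(benzyloxy)-3-(methoxymethoxy)phenyl]-2-hydroxybut-3-enyl]-4-hydroxy-2H-pyran-2-one | OC(/C=C/c1ccc(OCc2ccccc2)c(OCOC)c1)Cc1cc(O)cc(=O)o1
F6 | step 6 | racemic 7-(benzyloxy)-2-[4-(benzyloxy)-3-(methoxymethoxy)phenyl]-5-hydroxy-3-iodo-2,3-dihydro-4H-chromen-4-one | O=C1C(I)C(c2ccc(OCc3ccccc3)c(OCOC)c2)Oc2cc(OCc3ccccc3)cc(O)c21
F7 | step 8 | dimethyl [5,7-bis(benzyloxy)-2-[4-(benzyloxy)-3-(methoxymethoxy)phenyl]-4-oxo-4H-chromen-3-yl]boronate | COB(OC)c1c(-c2ccc(OCc3ccccc3)c(OCOC)c2)oc2cc(OCc3ccccc3)cc(OCc3ccccc3)c2c1=O
F8 | step 10 | 4',5,7-tri-O-benzylquercetin 3,3'-bis(2,2,2-trichloroethyl sulfate) | O=c1c(OS(=O)(=O)OCC(Cl)(Cl)Cl)c(-c2ccc(OCc3ccccc3)c(OS(=O)(=O)OCC(Cl)(Cl)Cl)c2)oc2cc(OCc3ccccc3)cc(OCc3ccccc3)c12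
A1 | alternative 1 | 4',5,7-tri-O-benzyl-3'-O-(methoxymethyl)luteolin (identical with 12) | O=c1cc(-c2ccc(OCc3ccccc3)c(OCOC)c2)oc2cc(OCc3ccccc3)cc(OCc3ccccc3)c12
A2 | alternative 1 | 3,5-bis(benzyloxy)-2-iodophenol | Oc1cc(OCc2ccccc2)cc(OCc2ccccc2)c1I
A3 | alternative 1 | 1-(benzyloxy)-4-ethynyl-2-(methoxymethoxy)benzene | C#Cc1ccc(OCc2ccccc2)c(OCOC)c1
A4 | alternative 1 | carbon monoxide | [C-]#[O+]
A5 | alternative 2 | 4'-O-benzyl-3,3'-bis-O-(methoxymethyl)-7-O-(triisopropylsilyl)quercetin | COCOc1c(-c2ccc(OCc3ccccc3)c(OCOC)c2)oc2cc(O[Si](C(C)C)(C(C)C)C(C)C)cc(O)c2c1=O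
A6 | alternative 2 | 6-[4-(benzyloxy)-3-(methoxymethoxy)phenyl]-2-(diazoacetyl)-5-(methoxymethoxy)-4H-pyran-4-one | [N-]=[N+]=CC(=O)c1cc(=O)c(OCOC)c(-c2ccc(OCc3ccccc3)c(OCOC)c2)o1
A7 | alternative 2 | (triisopropylsilyloxy)acetylene | C#CO[Si](C(C)C)(C(C)C)C(C)C
A8 | alternative 2 | kojic acid (5-hydroxy-2-(hydroxymethyl)-4H-pyran-4-one) | O=c1cc(CO)occ1O
A9 | alternative 3 | 4',5,7-tri-O-benzyl-3'-O-(methoxymethyl)dihydroquercetin, racemic mixture of diastereomers | O=C1c2c(OCc3ccccc3)cc(OCc3ccccc3)cc2OC(c2ccc(OCc3ccccc3)c(OCOC)c2)C1O
A10 | alternative 3 | racemic 2,4-bis(benzyloxy)-6-[1-[4-(benzyloxy)-3-(methoxymethoxy)phenyl]-2-oxoethoxy]benzaldehyde | O=CC(Oc1cc(OCc2ccccc2)cc(OCc2ccccc2)c1C=O)c1ccc(OCc2ccccc2)c(OCOC)c1
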